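Locants follow ansamycin numbering: C1 = lactam carbonyl, C2–C15 = ansa chain, C16–C21 = arene (C16 bears C15, C18 and C21 bear O, C20 bears N). Target configuration: 2E,4Z,6S,7R,8E,10S,11R,12S,14S,15R. "Macrolactam" below means the 19-membered ring N, C1–C15, C16, C21, C20.

## The problem

The target is the hydroquinone form of a 19-membered ansa lactam whose C1–C15 chain bridges the meta positions C16 and C20 of a 2-aminohydroquinone. The chain holds a (2E,4Z)-dienamide, an E-trisubstituted C8=C9 olefin and seven stereocentres in three groups: C6/C7 (syn), C10/C11/C12 (syn, then anti) and C14/C15 (syn), with C12 and C14 1,3-anti across C13H2. C12 is the hub: through a ring it can control C14 and C15, and by Felkin induction C11. C6/C7 lie beyond the C8=C9 olefin, out of reach of any relay, and must be set on their own. Four chain oxygens are differentiated (C7 carbamate, C11 OMe, C12 free OH, C15 OMe), so each must enter separately or carry its own protecting group. The 4Z olefin, the allylic C7 carbamate, the benzylic C15 ether next to a phenol and the air-sensitive aminohydroquinone will not survive rough treatment; the hydroquinone must be unmasked last. The feature that makes the key step possible is the C7(O)–C8(CH3)=C9H unit: a 2-methyl allylic alcohol whose methyl-bearing carbon C8 is the one next to oxygenated C7, and which sits in the 19-membered ring directly opposite the lactam. This unit is the retron of a ring C8≡C9 triple bond followed by C7–OH-directed trans-hydrostannation and Sn→CH3 exchange; C8 and C9 each carry a stereocentre (C7, C10) accessible by ynal aldol and propargylation chemistry, and a 19-membered ring holds a triple bond without strain.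

## Retrosynthesis

**Arene oxidation level (43 ⇐ 42 ⇐ 41).** No C–C bond is cut. Hydroquinone 43 is traced to quinone 42 and then to the 18,21-dimethyl ether 41. The methyl ethers survive the whole route, where a free or silylated hydroquinone would not. The forward oxidative demethylation and mild reduction must spare the diene and the carbamate.

**C7 carbamate and C12 hydroxyl (41 ⇐ 40 ⇐ 38).** The O–C(O)NH2 bond at C7 and the O–Si bond at C12 are cut. Carbamoylating 38, in which C7–OH is free and C12 is a TBS ether, is the only point where the two secondary hydroxyls are told apart. The forward step needs an acylating agent that reacts with a hindered allylic alcohol but not with the anilide N–H.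

**C8–CH3 and C9–H (38 ⇐ 37 ⇐ 36 ⇐ 35).** The methyl on C8 and the hydrogen on C9 are removed, leading through stannane 37 to propargylic alcohol 36 and its TES ether 35. An olefination or olefin metathesis at C8=C9 would have to set E geometry between two branched centres with nothing to enforce it. Here geometry and regiochemistry both follow from the C7 hydroxyl, which steers tin to C8 in a trans addition. The precursor loses an alkene geometry and a methyl group.

**C8≡C9, the key cut (35 ⇐ 34).** The ring is opened at the triple bond to give acyclic diyne amide 34 with two methyl-capped alkynes. This bond is as far from the lactam as the ring allows and divides the chain into C1–C8 and C9–C15 halves of equal weight. No stereocentre or alkene geometry is at stake in the closure. The forward reaction must favour ring over oligomer and tolerate the anilide N–H, the silyl ethers and the diene.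

**N–C1 (34 ⇐ 20 + 32).** With the ring no longer closed at nitrogen, the amide bond becomes a plain intermolecular acylation of aniline 20 (C9–C15 and the arene, five stereocentres) by acid 32 (C1–C8, two stereocentres, both diene olefins).

**C10–C11 (20 ⇐ 19 ⇐ 18 ⇐ 17 + 4).** Cutting C10–C11 gives α-silyloxy aldehyde 17 and chiral allenylstannane 4. The forward SE2′ addition creates C10 and C11 and delivers the methyl-capped alkyne for the key step in the same operation. An aldol or crotylation here would leave a carbonyl or vinyl group to be converted into the alkyne. Reagent 4 comes from ynone 1 through alcohol 2 and mesylate 3, the one stereocentre set by catalysis.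

**C14–C15 and the C14 methyl (17 ⇐ 16 ⇐ 15 ⇐ 14 ⇐ 12 ⇐ 11 ⇐ 10 ⇐ 7 + 6).** C12 is bought in lactone 7. The aldol of its enolate (8, 9) with aldehyde 6 forms C14–C15 and sets C14 and C15 in one event from C12. The lactone carbonyl carbon then becomes the C14 methyl via lactol 12 and tosylhydrazone 13, which also frees C12–OH. An auxiliary aldol on 6 would leave C13 as a carbonyl to deoxygenate and C12 still to be set. Aldehyde 6 comes from phenol 5.

**C2=C3, C4=C5 and C6–C7 (32 ⇐ 31 ⇐ 29 ⇐ 28 ⇐ 27 ⇐ 26 ⇐ 25 ⇐ 24 ⇐ 21 + 22).** The 2E olefin is cut to Z-enal 30 (from alcohol 29), the 4Z olefin to aldehyde 27, and C6–C7 to imide 21 and but-2-ynal 22 (via enolate 23). Using 22 as the aldol acceptor brings in the second methyl-capped alkyne at no cost in steps. Each forward reaction is a standard geometry- or auxiliary-controlled olefination or aldol.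

## Roads not taken

**Alternative 1:** cut N–C1 in the ring; the forward key step is macrolactamisation of seco amino acid A1. This is the route most chemists would draw first. It asks the ring closure to solve nothing. A1 must already contain the C8=C9 olefin between two stereocentres and all seven stereocentres in one chain, so the synthesis is linear from the arene to C1. The chosen plan makes the ring closure generate the C8=C9 precursor and is convergent at the amide.

**Alternative 2:** cut C4=C5; the forward key step is ring-closing alkyne metathesis of enyne-yne A2 to cycloenyne A3, then Z-selective semi-reduction. This solves the 4Z olefin and the ring, but the harder C8=C9 olefin must still be built linearly inside A2. The two fragments are very unequal (a six-carbon enynoic acid against the whole C5–C15 chain). The last alkene-forming step is a semi-reduction of a conjugated enyne next to other olefins, where over-reduction cannot be excluded. The chosen cut uses the C7 oxygen as a directing group and splits the chain in the middle.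

**Alternative 3:** cut C7–C8; the forward key step is a nickel-catalysed reductive alkyne–aldehyde macrocyclisation of ynal A4 (or the chromium-mediated variant from a vinyl iodide). It would give the ring, the E-trisubstituted olefin and C7 at once. But the C7 aldehyde in A4 has an α-stereocentre (C6) that is also the vinylogous position of the dienamide, so epimerisation and conjugation are likely. C–C bond formation at C8 rather than C9 is intrinsically weak for a methyl/sec-alkyl alkyne. The C7 configuration would rest on macrocyclic control that cannot be predicted. The chosen plan sets C7 by an auxiliary aldol and takes regiocontrol from the C7 hydroxyl.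

Key step: step 24

## Route

Step 1
Reactants: 1 pent-3-yn-2-one
Product: 2 (S)-pent-3-yn-2-ol
Conditions: RuCl[(S,S)-TsDPEN](p-cymene) (cat.), KOH (cat.), i-PrOH, rt
Reagents that add atoms: none
Why: Noyori asymmetric transfer hydrogenation of an α,β-acetylenic ketone; with the (S,S) catalyst the alkynyl group takes the role of aryl and the (S)-carbinol is expected. This is the only stereocentre set by catalysis and it is later transcribed into C10.

Step 2
Reactants: 2 (S)-pent-3-yn-2-ol
Product: 3 (S)-pent-3-yn-2-yl methanesulfonate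
Conditions: MsCl, Et3N, CH2Cl2, –78 °C
Reagents that add atoms: methanesulfonyl chloride CS(=O)(=O)Cl
Why: O-sulfonylation with retention at carbon; the propargylic mesylate is used cold and without storage.

Step 3
Reactants: 3 (S)-pent-3-yn-2-yl methanesulfonate
Product: 4 (aR)-tributyl(penta-2,3-dien-2-yl)stannane
Conditions: Bu3SnH, LDA, THF, 0 °C; CuBr·SMe2, –78 °C; then 3
Reagents that add atoms: tributyltin hydride CCCC[SnH](CCCC)CCCC
Why: anti SN2′ displacement of a propargylic mesylate by a stannylcuprate (Marshall allenylstannane synthesis); central chirality of 3 is transferred to the (aR) axis of the allene.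

Step 4
Reactants: 5 2-hydroxy-5-methoxy-3-nitrobenzaldehyde
Product: 6 2,5-dimethoxy-3-nitrobenzaldehyde
Conditions: MeI, K2CO3, DMF, rt
Reagents that add atoms: iodomethane CI
Why: Williamson O-methylation of an acidic o-nitrophenol.

Step 5
Reactants: 7 (S)-5-[(trityloxy)methyl]dihydrofuran-2(3H)-one; 6 2,5-dimethoxy-3-nitrobenzaldehyde
Product: 10 (3S,5S)-3-[(R)-(2,5-dimethoxy-3-nitrophenyl)(hydroxy)methyl]-5-[(trityloxy)methyl]dihydrofuran-2(3H)-one, via lithium enolate 8 (not isolated), via zinc enolate 9 (not isolated)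
Conditions: LDA, THF, –78 °C; ZnCl2; then 6, –78 → –40 °C; aq. NH4Cl
Reagents that add atoms: none
Why: Aldol addition of a γ-butyrolactone enolate through a Zimmerman–Traxler chair. C14 is set by 1,3-induction from C12, the aldehyde entering anti to the CH2OTr group; C15 is set by the ring-locked E-enolate, which gives the anti aldol (15R), the arrangement also favoured in the equilibrating zinc aldolate.

Step 6
Reactants: 10 aldol lactone
Product: 11 (3S,5S)-3-[(R)-(2,5-dimethoxy-3-nitrophenyl)(methoxy)methyl]-5-[(trityloxy)methyl]dihydrofuran-2(3H)-one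
Conditions: Me3OBF4, 1,8-bis(dimethylamino)naphthalene, 4 Å MS, CH2Cl2, rt
Reagents that add atoms: trimethyloxonium tetrafluoroborate C[O+](C)C.F[B-](F)(F)F
Why: O-methylation with Meerwein's salt under non-basic conditions, chosen so that the β-hydroxy lactone cannot undergo retro-aldol cleavage or elimination; the trityl ether is protected by the amine buffer.

Step 7
Reactants: 11 methoxy lactone
Product: 12 (3S,5S)-3-[(R)-(2,5-dimethoxy-3-nitrophenyl)(methoxy)methyl]-5-[(trityloxy)methyl]tetrahydrofuran-2-ol (both anomers)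
Conditions: DIBAL-H, CH2Cl2, –78 °C
Reagents that add atoms: none
Why: Partial reduction of a lactone to the lactol; the aluminium hemiacetal is stable at –78 °C and the nitroarene is not touched at this temperature.

Step 8
Reactants: 12 lactol
Product: 14 (2S,4S,5R)-5-(2,5-dimethoxy-3-nitrophenyl)-5-methoxy-4-methyl-1-(trityloxy)pentan-2-ol, via tosylhydrazone 13 (not isolated)
Conditions: TsNHNH2, THF, 45 °C; then catecholborane, CHCl3, 0 °C; NaOAc·3H2O, 60 °C
Reagents that add atoms: none
Why: The open hydroxy-aldehyde form of the lactol is trapped as its tosylhydrazone and reduced under Kabalka conditions (C=N hydroboration, then loss of sulfinate and N2). The former lactone carbonyl carbon becomes the C14 methyl and C12–OH is freed; C14 is not involved in the diazene collapse and should keep its configuration.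

Step 9
Reactants: 14 secondary alcohol
Product: 15 tert-butyl{[(2S,4S,5R)-5-(2,5-dimethoxy-3-nitrophenyl)-5-methoxy-4-methyl-1-(trityloxy)pentan-2-yl]oxy}dimethylsilane
Conditions: TBSOTf, 2,6-lutidine, CH2Cl2, –40 → 0 °C
Reagents that add atoms: tert-butyldimethylsilyl triflate CC(C)(C)[Si](C)(C)OS(=O)(=O)C(F)(F)F
Why: Silylation of the C12 hydroxyl; TBS is chosen because it survives the later TES cleavage and is a non-chelating α-substituent for step 12.

Step 10
Reactants: 15 trityl TBS bis-ether
Product: 16 (2S,4S,5R)-2-[(tert-butyldimethylsilyl)oxy]-5-(2,5-dimethoxy-3-nitrophenyl)-5-methoxy-4-methylpentan-1-ol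
Conditions: TsOH·H2O (cat.), MeOH/CH2Cl2, 0 °C
Reagents that add atoms: none
Why: Acid-catalysed solvolysis of the trityl ether (SN1, trityl cation trapped by methanol); a secondary TBS ether is stable under these conditions.

Step 11
Reactants: 16 primary alcohol
Product: 17 (2S,4S,5R)-2-[(tert-butyldimethylsilyl)oxy]-5-(2,5-dimethoxy-3-nitrophenyl)-5-methoxy-4-methylpentanal
Conditions: Dess–Martin periodinane, CH2Cl2, 0 °C → rt
Reagents that add atoms: none
Why: Dess–Martin oxidation under near-neutral conditions; the α-silyloxy aldehyde is used at once to avoid epimerisation at C12.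

Step 12
Reactants: 17 α-silyloxy aldehyde; 4 (aR)-tributyl(penta-2,3-dien-2-yl)stannane
Product: 18 (4S,5R,6S,8S,9R)-6-[(tert-butyldimethylsilyl)oxy]-9-(2,5-dimethoxy-3-nitrophenyl)-9-methoxy-4,8-dimethylnon-2-yn-5-ol
Conditions: BF3·OEt2, CH2Cl2, –78 °C
Reagents that add atoms: none
Why: Marshall SE2′ addition of a chiral allenylstannane to a BF3-activated aldehyde. C10 comes from the allene axis (anti SE2′, net retention relative to 3) and C11 from the open transition state, which gives the syn adduct. Polar Felkin–Anh attack anti to the C12 silyloxy group favours the same face (matched pair, 11,12-anti), and the methyl-capped alkyne needed for step 24 is formed directly.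

Step 13
Reactants: 18 homopropargylic alcohol
Product: 19 tert-butyl{[(4S,5R,6S,8S,9R)-9-(2,5-dimethoxy-3-nitrophenyl)-5,9-dimethoxy-4,8-dimethylnon-2-yn-6-yl]oxy}dimethylsilane
Conditions: MeOTf, 2,6-di-tert-butyl-4-methylpyridine, CH2Cl2, rt
Reagents that add atoms: methyl trifluoromethanesulfonate COS(=O)(=O)C(F)(F)F
Why: O-methylation of a hindered secondary alcohol with methyl triflate and a non-nucleophilic base; no alkoxide is formed, so the TBS group cannot migrate from O12 to O11.

Step 14
Reactants: 19 nitroarene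
Product: 20 3-[(1R,2S,4S,5R,6S)-4-[(tert-butyldimethylsilyl)oxy]-1,5-dimethoxy-2,6-dimethylnon-7-yn-1-yl]-2,5-dimethoxyaniline
Conditions: Zn, AcOH, EtOH, 0 °C → rt
Reagents that add atoms: none
Why: Dissolving-metal reduction of an aromatic nitro group to the aniline; the internal alkyne, the silyl ether and the benzylic ether (meta to the new amino group) are not affected.

Step 15
Reactants: 21 (R)-4-benzyl-3-propionyloxazolidin-2-one; 22 but-2-ynal
Product: 24 (R)-4-benzyl-3-[(2R,3R)-3-hydroxy-2-methylhex-4-ynoyl]oxazolidin-2-one, via boron enolate 23 (not isolated)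
Conditions: Bu2BOTf, Et3N, CH2Cl2, 0 °C; then 22, –78 → 0 °C; H2O2, pH 7 buffer, MeOH
Reagents that add atoms: none
Why: Evans boron aldol: the Z-boron enolate reacts through a closed chair on the face opposite the benzyl group, giving the syn aldol with C6 and C7 set together by the auxiliary; the ynal supplies the C8 alkyne with its methyl cap.

Step 16
Reactants: 24 aldol imide
Product: 25 (2R,3R)-3-hydroxy-N-methoxy-N,2-dimethylhex-4-ynamide
Conditions: MeNH(OMe)·HCl, AlMe3, CH2Cl2, –20 → 0 °C
Reagents that add atoms: N,O-dimethylhydroxylamine hydrochloride CNOC.Cl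
Why: Aluminium-amide transamination of the imide to the Weinreb amide, assisted by the free β-hydroxyl; the auxiliary is recovered.

Step 17
Reactants: 25 hydroxy Weinreb amide
Product: 26 (2R,3R)-N-methoxy-N,2-dimethyl-3-[(triethylsilyl)oxy]hex-4-ynamide
Conditions: TESCl, imidazole, DMF, 0 °C → rt
Reagents that add atoms: chlorotriethylsilane CC[Si](CC)(CC)Cl
Why: Silylation of the C7 hydroxyl; TES is chosen because it can later be removed in the presence of the C12 TBS ether.

Step 18
Reactants: 26 silyl Weinreb amide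
Product: 27 (2R,3R)-2-methyl-3-[(triethylsilyl)oxy]hex-4-ynal
Conditions: DIBAL-H, THF, –78 °C
Reagents that add atoms: none
Why: Reduction of a Weinreb amide stops at the chelated tetrahedral intermediate and gives the aldehyde on work-up; the α-methyl aldehyde is used directly.

Step 19
Reactants: 27 aldehyde
Product: 28 methyl (2Z,4S,5R)-4-methyl-5-[(triethylsilyl)oxy]oct-2-en-6-ynoate
Conditions: (CF3CH2O)2P(O)CH2CO2Me, KHMDS, 18-crown-6, THF, –78 °C
Reagents that add atoms: methyl bis(2,2,2-trifluoroethyl)phosphonoacetate COC(=O)CP(=O)(OCC(F)(F)F)OCC(F)(F)F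
Why: Still–Gennari olefination; fast, irreversible elimination from the syn oxaphosphetane gives the Z-enoate, which becomes the 4Z olefin.

Step 20
Reactants: 28 Z-enoate
Product: 29 (2Z,4S,5R)-4-methyl-5-[(triethylsilyl)oxy]oct-2-en-6-yn-1-ol
Conditions: DIBAL-H, CH2Cl2, –78 °C
Reagents that add atoms: none
Why: 1,2-Reduction of the conjugated ester to the allylic alcohol with retention of the Z geometry.

Step 21
Reactants: 29 Z-allylic alcohol
Product: 31 methyl (2E,4Z,6S,7R)-2,6-dimethyl-7-[(triethylsilyl)oxy]deca-2,4-dien-8-ynoate, via Z-enal 30 (not isolated)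
Conditions: MnO2, Ph3P=C(Me)CO2Me, CH2Cl2, rt → 40 °C
Reagents that add atoms: methyl 2-(triphenylphosphoranylidene)propanoate COC(=O)C(C)=P(c1ccccc1)(c1ccccc1)c1ccccc1
Why: Tandem allylic oxidation and Wittig olefination; the Z-enal is trapped as it forms and so has little time to isomerise, and the stabilised α-methyl ylide gives the 2E trisubstituted olefin.

Step 22
Reactants: 31 methyl dienoate
Product: 32 (2E,4Z,6S,7R)-2,6-dimethyl-7-[(triethylsilyl)oxy]deca-2,4-dien-8-ynoic acid
Conditions: LiOH, THF/MeOH/H2O, 0 °C → rt; aq. HCl to pH 4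
Reagents that add atoms: lithium hydroxide [Li+].[OH-]
Why: Saponification of the methyl ester; the hindered secondary TES ether should survive short exposure to cold hydroxide.

Step 23
Reactants: 32 dienoic acid; 20 aniline
Product: 34 (2E,4Z,6S,7R)-N-{3-[(1R,2S,4S,5R,6S)-4-[(tert-butyldimethylsilyl)oxy]-1,5-dimethoxy-2,6-dimethylnon-7-yn-1-yl]-2,5-dimethoxyphenyl}-2,6-dimethyl-7-[(triethylsilyl)oxy]deca-2,4-dien-8-ynamide, via acid chloride 33 (not isolated)
Conditions: 1-chloro-N,N,2-trimethylprop-1-en-1-amine, CH2Cl2, 0 °C; then 20, pyridine, 0 °C → rt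
Reagents that add atoms: none
Why: Acid chloride formation with Ghosez's reagent under neutral conditions (silyl ether and Z-olefin preserved), then N-acylation of the moderately hindered aniline; this joins the two halves.

Step 24
Reactants: 34 diyne amide
Product: 35 cycloalkyne macrolactam with C8≡C9 and no methyl on C8 (7-O-TES; 12-O-TBS; 18,21-di-O-methyl)
Conditions: [Mo(≡CC6H4-4-OMe)(OSiPh3)3] (15 mol%), 5 Å MS, toluene (2 mM), 80 °C
Reagents that add atoms: none
Why: Ring-closing alkyne metathesis: the Mo alkylidyne adds to one methyl-capped alkyne in a [2+2] step, the metallacyclobutadiene opens with loss of but-2-yne, and the substrate-bound alkylidyne repeats the sequence on the second alkyne of the same molecule. The closest known reaction type is the macrocyclisation of diynes bearing propargylic silyl ethers to cycloalkynes that are then turned into 2-methyl allylic alcohols. The ring closed is the 19-membered lactam (N, C1–C15, C16, C21, C20), closed by metathesis at C8≡C9, the bond farthest from the amide, to give an unstrained cycloalkyne. No stereocentre is formed: all seven are already in 34 and none is at risk, and the C8=C9 geometry is deferred to steps 26 and 27. The step needs alkyne-over-alkene and ring-over-oligomer selectivity. Alkylidynes do not engage C=C bonds, so the (2E,4Z)-diene is left alone; the identical methyl caps mean only but-2-yne is lost, and its capture by the sieves at high dilution drives the reversible process toward the monomeric ring. The anilide N–H and the silyl and methyl ethers are within the tolerance of silanolate-ligated Mo alkylidynes.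

Step 25
Reactants: 35 cycloalkyne bis-silyl ether
Product: 36 cycloalkyne macrolactam with free C7–OH (12-O-TBS; 18,21-di-O-methyl)
Conditions: PPTS, MeOH/CH2Cl2, 0 °C
Reagents that add atoms: none
Why: Selective acid-catalysed methanolysis of the TES ether, which is far more labile than the secondary TBS ether at C12; this frees the directing hydroxyl.

Step 26
Reactants: 36 propargylic alcohol
Product: 37 (8Z)-8-(tributylstannyl) macrolactam with free C7–OH (12-O-TBS; 18,21-di-O-methyl)
Conditions: Bu3SnH, [Cp*RuCl]4 (cat.), CH2Cl2, rt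
Reagents that add atoms: tributyltin hydride CCCC[SnH](CCCC)CCCC
Why: Ruthenium-catalysed trans-hydrostannation of an internal alkyne. A hydrogen bond from C7–OH to the chloride on ruthenium places tin on the proximal carbon C8 and hydrogen on C9 in an anti addition, so C7 and C10 end up trans. Olefins, including the diene, are not hydrostannylated under these conditions.

Step 27
Reactants: 37 alkenylstannane
Product: 38 (8E)-8-methyl macrolactam with free C7–OH (12-O-TBS; 18,21-di-O-methyl)
Conditions: MeI, CuTC, [Bu4N][Ph2PO2], Pd(PPh3)4 (cat.), DMF, rt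
Reagents that add atoms: iodomethane CI
Why: Copper-assisted Stille-type C-methylation of an alkenylstannane with retention of geometry, under base- and fluoride-free conditions that tolerate the adjacent free hydroxyl; the phosphinate salt removes the tin by-product.

Step 28
Reactants: 38 allylic alcohol
Product: 40 7-O-carbamoyl macrolactam (12-O-TBS; 18,21-di-O-methyl), via trichloroacetyl carbamate 39 (not isolated)
Conditions: Cl3CC(O)NCO, CH2Cl2, 0 °C; then K2CO3, MeOH, 0 °C
Reagents that add atoms: trichloroacetyl isocyanate O=C=NC(=O)C(Cl)(Cl)Cl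
Why: Addition of the hindered C7 hydroxyl to an acyl isocyanate followed by methanolysis of the trichloroacetyl group gives the primary carbamate; C12 is still silylated, so only C7 reacts.

Step 29
Reactants: 40 carbamate TBS ether
Product: 41 18,21-di-O-methyl ether of the target (free C12–OH)
Conditions: HF·pyridine, pyridine, THF, 0 °C → rt
Reagents that add atoms: none
Why: Buffered fluoride desilylation of the secondary TBS ether; the allylic carbamate and the benzylic ether are stable to these conditions.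

Step 30
Reactants: 41 dimethyl ether
Product: 43 CNP0548031.1 (hydroquinone target), via quinone 42 (not isolated)
Conditions: CAN, MeCN/H2O, 0 °C; then aq. Na2S2O4, EtOAc, rt (argon)
Reagents that add atoms: water O
Why: Oxidative demethylation of the p-dimethoxy anilide to the p-quinone (a reaction type established on this ring system), with water supplying the quinone oxygens; the crude quinone is reduced with dithionite in the same work-up and the hydroquinone is handled under argon.

## Compound list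

1 | pent-3-yn-2-one | CC#CC(C)=O | starting material
2 | (S)-pent-3-yn-2-ol | CC#C[C@H](C)O | intermediate
3 | (S)-pent-3-yn-2-yl methanesulfonate | CC#C[C@H](C)OS(C)(=O)=O | intermediate
4 | (aR)-tributyl(penta-2,3-dien-2-yl)stannane | CCCC[Sn](CCCC)(CCCC)C(C)=[C@@]=C(C)[H] | intermediate
5 | 2-hydroxy-5-methoxy-3-nitrobenzaldehyde | O=Cc1cc(OC)cc([N+](=O)[O-])c1O | starting material
6 | 2,5-dimethoxy-3-nitrobenzaldehyde | O=Cc1cc(OC)cc([N+](=O)[O-])c1OC | intermediate
7 | (S)-5-[(trityloxy)methyl]dihydrofuran-2(3H)-one | O=C1CC[C@@H](COC(c2ccccc2)(c2ccccc2)c2ccccc2)O1 | starting material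
8 | lithium (S)-5-[(trityloxy)methyl]-4,5-dihydrofuran-2-olate | [Li]OC1=CC[C@@H](COC(c2ccccc2)(c2ccccc2)c2ccccc2)O1 | intermediate
9 | chlorozinc (S)-5-[(trityloxy)methyl]-4,5-dihydrofuran-2-olate | Cl[Zn]OC1=CC[C@@H](COC(c2ccccc2)(c2ccccc2)c2ccccc2)O1 | intermediate
10 | (3S,5S)-3-[(R)-(2,5-dimethoxy-3-nitrophenyl)(hydroxy)methyl]-5-[(trityloxy)methyl]dihydrofuran-2(3H)-one | O[C@@H](c1cc(OC)cc([N+](=O)[O-])c1OC)[C@@H]1C[C@@H](COC(c2ccccc2)(c2ccccc2)c2ccccc2)OC1=O | intermediate
11 | (3S,5S)-3-[(R)-(2,5-dimethoxy-3-nitrophenyl)(methoxy)methyl]-5-[(trityloxy)methyl]dihydrofuran-2(3H)-one | CO[C@@H](c1cc(OC)cc([N+](=O)[O-])c1OC)[C@@H]1C[C@@H](COC(c2ccccc2)(c2ccccc2)c2ccccc2)OC1=O | intermediate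
12 | (3S,5S)-3-[(R)-(2,5-dimethoxy-3-nitrophenyl)(methoxy)methyl]-5-[(trityloxy)methyl]tetrahydrofuran-2-ol, both anomers | CO[C@@H](c1cc(OC)cc([N+](=O)[O-])c1OC)[C@@H]1C[C@@H](COC(c2ccccc2)(c2ccccc2)c2ccccc2)OC1O | intermediate
13 | N'-[(1E,2R,4S)-2-[(R)-(2,5-dimethoxy-3-nitrophenyl)(methoxy)methyl]-4-hydroxy-5-(trityloxy)pentylidene]-4-methylbenzenesulfonohydrazide | CO[C@@H](c1cc(OC)cc([N+](=O)[O-])c1OC)[C@@H](/C=N/NS(=O)(=O)c1ccc(C)cc1)C[C@H](O)COC(c2ccccc2)(c2ccccc2)c2ccccc2 | intermediate
14 | (2S,4S,5R)-5-(2,5-dimethoxy-3-nitrophenyl)-5-methoxy-4-methyl-1-(trityloxy)pentan-2-ol | CO[C@@H](c1cc(OC)cc([N+](=O)[O-])c1OC)[C@@H](C)C[C@H](O)COC(c2ccccc2)(c2ccccc2)c2ccccc2 | intermediate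
15 | tert-butyl{[(2S,4S,5R)-5-(2,5-dimethoxy-3-nitrophenyl)-5-methoxy-4-methyl-1-(trityloxy)pentan-2-yl]oxy}dimethylsilane | CO[C@@H](c1cc(OC)cc([N+](=O)[O-])c1OC)[C@@H](C)C[C@H](O[Si](C)(C)C(C)(C)C)COC(c2ccccc2)(c2ccccc2)c2ccccc2 | intermediate
16 | (2S,4S,5R)-2-[(tert-butyldimethylsilyl)oxy]-5-(2,5-dimethoxy-3-nitrophenyl)-5-methoxy-4-methylpentan-1-ol | CO[C@@H](c1cc(OC)cc([N+](=O)[O-])c1OC)[C@@H](C)C[C@H](O[Si](C)(C)C(C)(C)C)CO | intermediate
17 | (2S,4S,5R)-2-[(tert-butyldimethylsilyl)oxy]-5-(2,5-dimethoxy-3-nitrophenyl)-5-methoxy-4-methylpentanal | CO[C@@H](c1cc(OC)cc([N+](=O)[O-])c1OC)[C@@H](C)C[C@H](O[Si](C)(C)C(C)(C)C)C=O | intermediate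
18 | (4S,5R,6S,8S,9R)-6-[(tert-butyldimethylsilyl)oxy]-9-(2,5-dimethoxy-3-nitrophenyl)-9-methoxy-4,8-dimethylnon-2-yn-5-ol | CO[C@@H](c1cc(OC)cc([N+](=O)[O-])c1OC)[C@@H](C)C[C@H](O[Si](C)(C)C(C)(C)C)[C@H](O)[C@@H](C)C#CC | intermediate
19 | tert-butyl{[(4S,5R,6S,8S,9R)-9-(2,5-dimethoxy-3-nitrophenyl)-5,9-dimethoxy-4,8-dimethylnon-2-yn-6-yl]oxy}dimethylsilane | CO[C@@H](c1cc(OC)cc([N+](=O)[O-])c1OC)[C@@H](C)C[C@H](O[Si](C)(C)C(C)(C)C)[C@H](OC)[C@@H](C)C#CC | intermediate
20 | 3-[(1R,2S,4S,5R,6S)-4-[(tert-butyldimethylsilyl)oxy]-1,5-dimethoxy-2,6-dimethylnon-7-yn-1-yl]-2,5-dimethoxyaniline | CO[C@@H](c1cc(OC)cc(N)c1OC)[C@@H](C)C[C@H](O[Si](C)(C)C(C)(C)C)[C@H](OC)[C@@H](C)C#CC | intermediate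
21 | (R)-4-benzyl-3-propionyloxazolidin-2-one | CCC(=O)N1[C@H](Cc2ccccc2)COC1=O | starting material
22 | but-2-ynal | CC#CC=O | starting material
23 | (R,Z)-4-benzyl-3-[1-(dibutylboryloxy)prop-1-en-1-yl]oxazolidin-2-one | C/C=C(\OB(CCCC)CCCC)N1[C@H](Cc2ccccc2)COC1=O | intermediate
24 | (R)-4-benzyl-3-[(2R,3R)-3-hydroxy-2-methylhex-4-ynoyl]oxazolidin-2-one | CC#C[C@H](O)[C@@H](C)C(=O)N1[C@H](Cc2ccccc2)COC1=O | intermediate
25 | (2R,3R)-3-hydroxy-N-methoxy-N,2-dimethylhex-4-ynamide | CC#C[C@H](O)[C@@H](C)C(=O)N(C)OC | intermediate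
26 | (2R,3R)-N-methoxy-N,2-dimethyl-3-[(triethylsilyl)oxy]hex-4-ynamide | CC#C[C@H](O[Si](CC)(CC)CC)[C@@H](C)C(=O)N(C)OC | intermediate
27 | (2R,3R)-2-methyl-3-[(triethylsilyl)oxy]hex-4-ynal | CC#C[C@H](O[Si](CC)(CC)CC)[C@@H](C)C=O | intermediate
28 | methyl (2Z,4S,5R)-4-methyl-5-[(triethylsilyl)oxy]oct-2-en-6-ynoate | CC#C[C@H](O[Si](CC)(CC)CC)[C@@H](C)/C=C\C(=O)OC | intermediate
29 | (2Z,4S,5R)-4-methyl-5-[(triethylsilyl)oxy]oct-2-en-6-yn-1-ol | CC#C[C@H](O[Si](CC)(CC)CC)[C@@H](C)/C=C\CO | intermediate
30 | (2Z,4S,5R)-4-methyl-5-[(triethylsilyl)oxy]oct-2-en-6-ynal | CC#C[C@H](O[Si](CC)(CC)CC)[C@@H](C)/C=C\C=O | intermediate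
31 | methyl (2E,4Z,6S,7R)-2,6-dimethyl-7-[(triethylsilyl)oxy]deca-2,4-dien-8-ynoate | CC#C[C@H](O[Si](CC)(CC)CC)[C@@H](C)/C=C\C=C(/C)C(=O)OC | intermediate
32 | (2E,4Z,6S,7R)-2,6-dimethyl-7-[(triethylsilyl)oxy]deca-2,4-dien-8-ynoic acid | CC#C[C@H](O[Si](CC)(CC)CC)[C@@H](C)/C=C\C=C(/C)C(O)=O | intermediate
33 | (2E,4Z,6S,7R)-2,6-dimethyl-7-[(triethylsilyl)oxy]deca-2,4-dien-8-ynoyl chloride | CC#C[C@H](O[Si](CC)(CC)CC)[C@@H](C)/C=C\C=C(/C)C(Cl)=O | intermediate
34 | (2E,4Z,6S,7R)-N-{3-[(1R,2S,4S,5R,6S)-4-[(tert-butyldimethylsilyl)oxy]-1,5-dimethoxy-2,6-dimethylnon-7-yn-1-yl]-2,5-dimethoxyphenyl}-2,6-dimethyl-7-[(triethylsilyl)oxy]deca-2,4-dien-8-ynamide | CC#C[C@H](O[Si](CC)(CC)CC)[C@@H](C)/C=C\C=C(/C)C(=O)Nc1cc(OC)cc(c1OC)[C@H](OC)[C@@H](C)C[C@@H]([C@H](OC)[C@@H](C)C#CC)O[Si](C)(C)C(C)(C)C | intermediate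
35 | (2E,4Z,6S,7R,10S,11R,12S,14S,15R) macrolactam with C8≡C9 and no methyl on C8: 2,6,10,14-tetramethyl, 11,15,18,21-tetramethoxy, 7-OTES, 12-OTBS | CO[C@@H]1[C@@H](C)C#C[C@H](O[Si](CC)(CC)CC)[C@@H](C)/C=C\C=C(/C)C(=O)Nc2cc(OC)cc(c2OC)[C@H](OC)[C@@H](C)C[C@@H]1O[Si](C)(C)C(C)(C)C | intermediate
36 | as 35 with free 7-OH | CO[C@@H]1[C@@H](C)C#C[C@H](O)[C@@H](C)/C=C\C=C(/C)C(=O)Nc2cc(OC)cc(c2OC)[C@H](OC)[C@@H](C)C[C@@H]1O[Si](C)(C)C(C)(C)C | intermediate
37 | (2E,4Z,8Z,6S,7R,10S,11R,12S,14S,15R) macrolactam with C8=C9, 8-SnBu3, 7-OH, 12-OTBS, 11,15,18,21-tetramethoxy | CO[C@@H]1[C@@H](C)/C=C(\[Sn](CCCC)(CCCC)CCCC)[C@H](O)[C@@H](C)/C=C\C=C(/C)C(=O)Nc2cc(OC)cc(c2OC)[C@H](OC)[C@@H](C)C[C@@H]1O[Si](C)(C)C(C)(C)C | intermediate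
38 | (2E,4Z,8E,6S,7R,10S,11R,12S,14S,15R) macrolactam with 8-methyl, 7-OH, 12-OTBS, 11,15,18,21-tetramethoxy | CO[C@@H]1[C@@H](C)/C=C(\C)[C@H](O)[C@@H](C)/C=C\C=C(/C)C(=O)Nc2cc(OC)cc(c2OC)[C@H](OC)[C@@H](C)C[C@@H]1O[Si](C)(C)C(C)(C)C | intermediate
39 | as 38 with 7-O-C(O)NHC(O)CCl3 | CO[C@@H]1[C@@H](C)/C=C(\C)[C@H](OC(=O)NC(=O)C(Cl)(Cl)Cl)[C@@H](C)/C=C\C=C(/C)C(=O)Nc2cc(OC)cc(c2OC)[C@H](OC)[C@@H](C)C[C@@H]1O[Si](C)(C)C(C)(C)C | intermediate
40 | as 38 with 7-O-C(O)NH2 (12-OTBS) | CO[C@@H]1[C@@H](C)/C=C(\C)[C@H](OC(N)=O)[C@@H](C)/C=C\C=C(/C)C(=O)Nc2cc(OC)cc(c2OC)[C@H](OC)[C@@H](C)C[C@@H]1O[Si](C)(C)C(C)(C)C | intermediate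
41 | 18,21-di-O-methyl ether of the target (7-carbamate, 12-OH) | CO[C@@H]1[C@@H](C)/C=C(\C)[C@H](OC(N)=O)[C@@H](C)/C=C\C=C(/C)C(=O)Nc2cc(OC)cc(c2OC)[C@H](OC)[C@@H](C)C[C@@H]1O | intermediate
42 | 18,21-quinone corresponding to the target | CO[C@@H]1[C@@H](C)/C=C(\C)[C@H](OC(N)=O)[C@@H](C)/C=C\C=C(/C)C(=O)NC2=CC(=O)C=C(C2=O)[C@H](OC)[C@@H](C)C[C@@H]1O | intermediate
43 | CNP0548031.1: (2E,4Z,8E,6S,7R,10S,11R,12S,14S,15R)-7-carbamoyloxy-12,18,21-trihydroxy-11,15-dimethoxy-2,6,8,10,14-pentamethyl macrolactam | CO[C@@H]1[C@@H](C)/C=C(\C)[C@H](OC(N)=O)[C@@H](C)/C=C\C=C(/C)C(=O)Nc2cc(O)cc(c2O)[C@H](OC)[C@@H](C)C[C@@H]1O | target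

## Step count and risk

Total: 30 steps. Longest linear sequence: 19 steps (5 → 6, steps 4–14, then steps 23–30). The acid branch (steps 15–22) and the reagent branch (steps 1–3) are shorter.

**Step 24 (key step).** Catalyst deactivation by the anilide N–H and the neighbouring methoxy group, or slow metathesis at two α-branched alkynes, could let oligomerisation outrun ring closure. The fallback moves the ring closure to the amide. It sets out from 19 and 31: alkyne cross-metathesis with 31 in excess (same Mo catalyst, no N–H present) should give methyl (2E,4Z,6S,7R,10S,11R,12S,14S,15R)-12-[(tert-butyldimethylsilyl)oxy]-15-(2,5-dimethoxy-3-nitrophenyl)-11,15-dimethoxy-2,6,10,14-tetramethyl-7-[(triethylsilyl)oxy]pentadeca-2,4-dien-8-ynoate F1. Zn/AcOH reduction gives the corresponding 3-amino-2,5-dimethoxyphenyl ester F2, and LiOH the amino acid F3. Macrolactamisation (BOP-Cl, i-Pr2NEt, toluene, high dilution) comes back to the route at 35. If the cause is steric hindrance at the alkynes, this fallback suffers too.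

**Step 5.** Poor anti/syn selectivity at C15, or erosion by retro-aldol equilibration, would give a mixture of carbinol epimers. The fallback sets C15 by ketone reduction instead of aldol topology. It sets out from the epimer mixture of 10: Dess–Martin oxidation gives (3S,5S)-3-(2,5-dimethoxy-3-nitrobenzoyl)-5-[(trityloxy)methyl]dihydrofuran-2(3H)-one F4. Noyori transfer hydrogenation with the (R,R)-TsDPEN ruthenium catalyst (HCO2H/Et3N) should give the 15R carbinol while the labile C14 settles in the trans lactone, returning to 10.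

**Step 8.** The hydrazone could lose the β-methoxy group at C15 by elimination, or epimerise at C14 through its ene-hydrazine tautomer, and the lactol may open only slowly. The fallback removes the oxygen by stepwise reduction. It sets out from 11: LiBH4 gives (2S,4R)-4-[(R)-(2,5-dimethoxy-3-nitrophenyl)(methoxy)methyl]-1-(trityloxy)pentane-2,5-diol F5. TBSOTf gives its 2,5-bis(tert-butyldimethylsilyl) ether F6; HF·pyridine cleaves the primary silyl ether to the 5-alcohol 2-TBS ether F7; I2/PPh3/imidazole gives the 5-iodide 2-TBS ether F8; NaBH4 in DMSO reduces the iodide and returns to the route at 15.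

**Step 21.** The Z-enal may isomerise to E on the oxidant before the less reactive α-methyl ylide traps it. The fallback builds the diene by cross-coupling. It sets out from 27: Stork–Zhao olefination (Ph3P=CHI) gives triethyl{[(1Z,3S,4R)-1-iodo-3-methylhept-1-en-5-yn-4-yl]oxy}silane F9. Suzuki–Miyaura coupling with methyl (E)-2-methyl-3-(4,4,5,5-tetramethyl-1,3,2-dioxaborolan-2-yl)acrylate (Pd(PPh3)4, aq. K3PO4) returns to 31.

**Step 27.** Protodestannylation next to the free hydroxyl could compete with methyl transfer at the hindered alkenyl tin. The fallback reverses the polarity of the coupling. It sets out from 37: iododestannylation (I2, CH2Cl2, 0 °C) gives the (8Z)-8-iodo macrolactam with free 7-OH and 12-OTBS F10. Negishi coupling with MeZnCl (Pd(PPh3)4, THF) returns to 38.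

## Further compounds

F1 | step 24 | methyl (2E,4Z,6S,7R,10S,11R,12S,14S,15R)-12-[(tert-butyldimethylsilyl)oxy]-15-(2,5-dimethoxy-3-nitrophenyl)-11,15-dimethoxy-2,6,10,14-tetramethyl-7-[(triethylsilyl)oxy]pentadeca-2,4-dien-8-ynoate | COC(=O)/C(C)=C/C=C\[C@H](C)[C@@H](O[Si](CC)(CC)CC)C#C[C@H](C)[C@@H](OC)[C@@H](O[Si](C)(C)C(C)(C)C)C[C@H](C)[C@@H](OC)c1cc(OC)cc([N+](=O)[O-])c1OC
F2 | step 24 | 3-amino-2,5-dimethoxyphenyl analogue of F1 (amino ester) | COC(=O)/C(C)=C/C=C\[C@H](C)[C@@H](O[Si](CC)(CC)CC)C#C[C@H](C)[C@@H](OC)[C@@H](O[Si](C)(C)C(C)(C)C)C[C@H](C)[C@@H](OC)c1cc(OC)cc(N)c1OC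
F3 | step 24 | carboxylic acid of F2 (seco amino acid of 35) | OC(=O)/C(C)=C/C=C\[C@H](C)[C@@H](O[Si](CC)(CC)CC)C#C[C@H](C)[C@@H](OC)[C@@H](O[Si](C)(C)C(C)(C)C)C[C@H](C)[C@@H](OC)c1cc(OC)cc(N)c1OC
F4 | step 5 | (3S,5S)-3-(2,5-dimethoxy-3-nitrobenzoyl)-5-[(trityloxy)methyl]dihydrofuran-2(3H)-one | O=C(c1cc(OC)cc([N+](=O)[O-])c1OC)[C@@H]1C[C@@H](COC(c2ccccc2)(c2ccccc2)c2ccccc2)OC1=O
F5 | step 8 | (2S,4R)-4-[(R)-(2,5-dimethoxy-3-nitrophenyl)(methoxy)methyl]-1-(trityloxy)pentane-2,5-diol | CO[C@@H](c1cc(OC)cc([N+](=O)[O-])c1OC)[C@@H](CO)C[C@H](O)COC(c2ccccc2)(c2ccccc2)c2ccccc2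
F6 | step 8 | 2,5-bis(tert-butyldimethylsilyl) ether of F5 | CO[C@@H](c1cc(OC)cc([N+](=O)[O-])c1OC)[C@@H](CO[Si](C)(C)C(C)(C)C)C[C@H](O[Si](C)(C)C(C)(C)C)COC(c2ccccc2)(c2ccccc2)c2ccccc2
F7 | step 8 | 2-O-TBS ether of F5 with free primary 5-OH | CO[C@@H](c1cc(OC)cc([N+](=O)[O-])c1OC)[C@@H](CO)C[C@H](O[Si](C)(C)C(C)(C)C)COC(c2ccccc2)(c2ccccc2)c2ccccc2
F8 | step 8 | primary iodide from F7 (CH2I on C14; 2-O-TBS) | CO[C@@H](c1cc(OC)cc([N+](=O)[O-])c1OC)[C@@H](CI)C[C@H](O[Si](C)(C)C(C)(C)C)COC(c2ccccc2)(c2ccccc2)c2ccccc2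
F9 | step 21 | triethyl{[(1Z,3S,4R)-1-iodo-3-methylhept-1-en-5-yn-4-yl]oxy}silane | CC#C[C@H](O[Si](CC)(CC)CC)[C@@H](C)/C=C\I
F10 | step 27 | (8Z)-8-iodo macrolactam with 7-OH, 12-OTBS, 11,15,18,21-tetramethoxy | CO[C@@H]1[C@@H](C)/C=C(\I)[C@H](O)[C@@H](C)/C=C\C=C(/C)C(=O)Nc2cc(OC)cc(c2OC)[C@H](OC)[C@@H](C)C[C@@H]1O[Si](C)(C)C(C)(C)C
A1 | alternative 1 | (2E,4Z,6S,7R,8E,10S,11R,12S,14S,15R)-15-(3-amino-2,5-dimethoxyphenyl)-12-[(tert-butyldimethylsilyl)oxy]-7-(carbamoyloxy)-11,15-dimethoxy-2,6,8,10,14-pentamethylpentadeca-2,4,8-trienoic acid | OC(=O)/C(C)=C/C=C\[C@H](C)[C@@H](OC(N)=O)/C(C)=C/[C@H](C)[C@@H](OC)[C@@H](O[Si](C)(C)C(C)(C)C)C[C@H](C)[C@@H](OC)c1cc(OC)cc(N)c1OC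
A2 | alternative 2 | (E)-2-methylhex-2-en-4-ynamide of the C5–C15 aniline bearing a C5≡C–CH3 terminus (7-OTES, 12-OTBS, 8E olefin in place) | CC#C/C=C(\C)C(=O)Nc1cc(OC)cc(c1OC)[C@H](OC)[C@@H](C)C[C@@H]([C@H](OC)[C@@H](C)/C=C(\C)[C@H](O[Si](CC)(CC)CC)[C@@H](C)C#CC)O[Si](C)(C)C(C)(C)C
A3 | alternative 2 | macrolactam with C4≡C5 (2E-en-4-yne), 8E olefin, 7-OTES, 12-OTBS, 18,21-dimethoxy | CO[C@@H]1[C@@H](C)/C=C(\C)[C@H](O[Si](CC)(CC)CC)[C@@H](C)C#C/C=C(\C)C(=O)Nc2cc(OC)cc(c2OC)[C@H](OC)[C@@H](C)C[C@@H]1O[Si](C)(C)C(C)(C)C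
A4 | alternative 3 | (2E,4Z,6S)-N-aryl-2,6-dimethyl-7-oxohepta-2,4-dienamide of aniline 20 (C7 aldehyde and C8≡C9 methyl alkyne in one chain) | O=C[C@@H](C)/C=C\C=C(/C)C(=O)Nc1cc(OC)cc(c1OC)[C@H](OC)[C@@H](C)C[C@@H]([C@H](OC)[C@@H](C)C#CC)O[Si](C)(C)C(C)(C)C
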